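The route cuts ring C of the dihydroflavonol at C3–C4: these two adjacent oxygen-bearing carbons are carried as a C3=C4 alkene that is dihydroxylated and oxidised afterwards. Ring-closing olefin metathesis between the vinyl group on C4a of ring A and the terminal alkene of an allylic aryl ether at O1 forms that bond and ring C in one operation and leaves the pre-set C2 stereocentre untouched. The metathesis substrate is an (S)-configured 1-arylallyl ether of a 2-vinylphenol, made by iridium-catalysed enantioselective allylic etherification. A symmetric 4-benzyloxy-3,5-dimethoxy ring A removes any regiochemical question, and the C5 methyl ether is cleaved last under chelation control.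

Key step: step 10

Remark: the C2 descriptor changes from S (compounds 14 and 15) to R (compounds 16 to 19) only because C3 gains CIP priority once it carries oxygen; the centre is never inverted.
Assumption: the (Sa,Sc,Sc) phosphoramidite is taken to deliver the (S)-branched ether; if a first run shows the opposite sense, the mirror-image ligand is used.

Step 1
Reactants: 1 3-hydroxy-4,5-dimethoxybenzaldehyde
Product: 2 3-(benzyloxy)-4,5-dimethoxybenzaldehyde
Conditions: BnBr, K2CO3, DMF, rt
Reagents that add atoms: benzyl bromide, BrCc1ccccc1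
Why: Williamson etherification of the only acidic OH with a reactive benzylic bromide, under which the non-enolisable aldehyde is inert.

Step 2
Reactants: 2 3-(benzyloxy)-4,5-dimethoxybenzaldehyde; 3 triethyl phosphonoacetate
Product: 4 ethyl (E)-3-[3-(benzyloxy)-4,5-dimethoxyphenyl]prop-2-enoate
Conditions: LiCl, DBU, MeCN, rt
Reagents that add atoms: none
Why: Horner–Wadsworth–Emmons olefination of an aromatic aldehyde with a stabilised phosphonate under mild LiCl/amine activation should give the (E)-cinnamate.

Step 3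
Reactants: 4 ethyl (E)-3-[3-(benzyloxy)-4,5-dimethoxyphenyl]prop-2-enoate
Product: 5 (E)-3-[3-(benzyloxy)-4,5-dimethoxyphenyl]prop-2-en-1-ol
Conditions: i-Bu2AlH (2.5 equiv), CH2Cl2, −78 °C to 0 °C; aq. Rochelle salt
Reagents that add atoms: none
Why: 1,2-reduction of the conjugated ester by the aluminium hydride should give the allylic alcohol without touching the alkene or the benzyl ether.

Step 4
Reactants: 5 (E)-3-[3-(benzyloxy)-4,5-dimethoxyphenyl]prop-2-en-1-ol
Product: 6 (E)-3-[3-(benzyloxy)-4,5-dimethoxyphenyl]prop-2-en-1-yl methyl carbonate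
Conditions: ClCO2Me, pyridine, CH2Cl2, 0 °C
Reagents that add atoms: methyl chloroformate, COC(Cl)=O
Why: O-acylation of the primary allylic alcohol gives the linear methyl carbonate, the leaving group needed for iridium-catalysed allylic substitution.

Step 5
Reactants: 7 syringaldehyde
Product: 8 4-(benzyloxy)-3,5-dimethoxybenzaldehyde
Conditions: BnBr, K2CO3, DMF, 60 °C
Reagents that add atoms: benzyl bromide, BrCc1ccccc1
Why: Williamson etherification of the single, flanked phenol, which warming in a dipolar aprotic solvent should drive to completion.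

Step 6
Reactants: 8 4-(benzyloxy)-3,5-dimethoxybenzaldehyde
Product: 10 4-(benzyloxy)-3,5-dimethoxyphenol, via aryl formate 9 (not isolated)
Conditions: mCPBA, CH2Cl2, 0 °C to rt; then K2CO3 (cat.), MeOH, rt
Reagents that add atoms: 3-chloroperbenzoic acid, OOC(=O)c1cccc(Cl)c1
Why: Dakin-type sequence, in which Baeyer–Villiger oxidation of the electron-rich benzaldehyde proceeds with aryl migration to the aryl formate and mild methanolysis then frees the phenol.

Step 7
Reactants: 10 4-(benzyloxy)-3,5-dimethoxyphenol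
Product: 11 3-(benzyloxy)-6-hydroxy-2,4-dimethoxybenzaldehyde
Conditions: MgCl2, Et3N, (CH2O)n, MeCN, reflux; aq. HCl work-up
Reagents that add atoms: paraformaldehyde (as formaldehyde), C=O
Why: Magnesium-mediated ortho-formylation of a phenol (Casnati–Skattebøl type), where the magnesium phenoxide directs formaldehyde to the ortho carbon, a second formaldehyde accepts hydride, and the two ortho positions are equivalent so only one aldehyde can form.

Step 8
Reactants: 11 3-(benzyloxy)-6-hydroxy-2,4-dimethoxybenzaldehyde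
Product: 12 4-(benzyloxy)-3,5-dimethoxy-2-vinylphenol
Conditions: Ph3PCH3Br (2.5 equiv), KOt-Bu (2.4 equiv), THF, 0 °C to rt; product used promptly in step 9
Reagents that add atoms: methyltriphenylphosphonium bromide, C[P+](c1ccccc1)(c1ccccc1)c1ccccc1.[Br-]
Why: Wittig methylenation with a non-stabilised ylide, in which the extra base covers the acidic phenol and the aldehyde of the resulting phenoxide is still expected to react.

Step 9
Reactants: 12 4-(benzyloxy)-3,5-dimethoxy-2-vinylphenol; 6 (E)-3-[3-(benzyloxy)-4,5-dimethoxyphenyl]prop-2-en-1-yl methyl carbonate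
Product: 14 (S)-2-(benzyloxy)-5-{1-[3-(benzyloxy)-4,5-dimethoxyphenyl]prop-2-en-1-yloxy}-1,3-dimethoxy-4-vinylbenzene, via lithium aryloxide 13 (not isolated)
Conditions: LiN(SiMe3)2 (1.0 equiv), THF, 0 °C; then 6, [Ir(cod)Cl]2 (2 mol %), (Sa,Sc,Sc)-O,O'-(1,1'-binaphthyl-2,2'-diyl)-N,N-bis(1-phenylethyl)phosphoramidite (4 mol %, pre-activated with n-PrNH2), THF, rt to 50 °C
Reagents that add atoms: none
Why: Iridium-catalysed enantioselective allylic etherification, in which the cyclometalated iridium phosphoramidite complex ionises the linear carbonate to an allyl complex that the aryloxide attacks at the aryl-bearing terminus, so the branched ether forms and the chiral ligand sets the future C2 centre as S.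

Step 10
Reactants: 14 (S)-2-(benzyloxy)-5-{1-[3-(benzyloxy)-4,5-dimethoxyphenyl]prop-2-en-1-yloxy}-1,3-dimethoxy-4-vinylbenzene
Product: 15 (2S)-6-(benzyloxy)-2-[3-(benzyloxy)-4,5-dimethoxyphenyl]-5,7-dimethoxy-2H-chromene
Conditions: second-generation Grubbs catalyst RuCl2(H2IMes)(PCy3)(=CHPh) (5 mol %), 1,4-benzoquinone (10 mol %), CH2Cl2 (0.01 M), 40 °C
Reagents that add atoms: none
Why: The ruthenium benzylidene should first exchange onto the less hindered vinyl group of the allylic ether; the new alkylidene then adds across the ring A vinyl group in a [2+2] step, and cycloreversion of the ruthenacyclobutane releases the chromene and a ruthenium methylidene that carries the chain with loss of ethene. The closest known reaction type is ring-closing metathesis of 2-vinylaryl allyl ethers to 2H-chromenes. Ring C closes as a six-membered ring with the new C3=C4 bond inside the ring, so the alkene is necessarily cis. No stereocentre is created, and C2 is not a reacting atom, so it keeps its S configuration provided that ruthenium hydride species do not migrate the allylic double bond, which the benzoquinone additive is there to suppress. The selectivity needed is cyclisation over intermolecular metathesis and over isomerisation; it is secured by two terminal alkenes placed for six-ring closure, by high dilution and by the irreversible escape of ethene.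

Step 11
Reactants: 15 (2S)-6-(benzyloxy)-2-[3-(benzyloxy)-4,5-dimethoxyphenyl]-5,7-dimethoxy-2H-chromene
Product: 16 (2R,3S,4S)-6-(benzyloxy)-2-[3-(benzyloxy)-4,5-dimethoxyphenyl]-5,7-dimethoxy-3,4-dihydro-2H-chromene-3,4-diol (2,3-trans, 3,4-cis)
Conditions: K2OsO4·2H2O (2 mol %), NMO (1.5 equiv), acetone/H2O, 0 °C to rt; aq. Na2SO3
Reagents that add atoms: N-methylmorpholine N-oxide, C[N+]1([O-])CCOCC1; water, O (both delivered through the oxo ligands of OsO4)
Why: Catalytic OsO4 dihydroxylation (Upjohn conditions) adds both oxygens to one face, and the C2 aryl group should direct the reagent to the opposite face of C3=C4, so the C3 oxygen is set trans to ring B and the C4 oxygen cis to it (substrate control).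

Step 12
Reactants: 16 (2R,3S,4S)-6-(benzyloxy)-2-[3-(benzyloxy)-4,5-dimethoxyphenyl]-5,7-dimethoxy-3,4-dihydro-2H-chromene-3,4-diol
Product: 17 (2R,3R)-6-(benzyloxy)-2-[3-(benzyloxy)-4,5-dimethoxyphenyl]-3-hydroxy-5,7-dimethoxy-2,3-dihydro-4H-chromen-4-one
Conditions: DDQ (1.2 equiv), CH2Cl2/pH 7 phosphate buffer, 0 °C to rt
Reagents that add atoms: none
Why: DDQ oxidation of an electron-rich benzylic alcohol by hydride abstraction, which should occur only at the C4 carbinol conjugated with the tri-oxygenated ring A and leave the non-benzylic C3 alcohol and its configuration alone, without the glycol cleavage that MnO2 can cause on cis-diols.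

Step 13
Reactants: 17 (2R,3R)-6-(benzyloxy)-2-[3-(benzyloxy)-4,5-dimethoxyphenyl]-3-hydroxy-5,7-dimethoxy-2,3-dihydro-4H-chromen-4-one
Product: 18 (2R,3R)-6-(benzyloxy)-2-[3-(benzyloxy)-4,5-dimethoxyphenyl]-3,5,7-trimethoxy-2,3-dihydro-4H-chromen-4-one
Conditions: MeI (excess), Ag2O (3 equiv), 4 Å MS, CH2Cl2, dark, rt to 40 °C
Reagents that add atoms: iodomethane, CI
Why: Purdie methylation, in which Ag2O activates iodomethane and takes up HI without a soluble base, so the alcohol next to the ketone should be etherified without enolisation-driven opening of ring C, the trans (2R,3R) arrangement being also the thermodynamically preferred one.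

Step 14
Reactants: 18 (2R,3R)-6-(benzyloxy)-2-[3-(benzyloxy)-4,5-dimethoxyphenyl]-3,5,7-trimethoxy-2,3-dihydro-4H-chromen-4-one
Product: 19 (2R,3R)-5,6-dihydroxy-2-(3-hydroxy-4,5-dimethoxyphenyl)-3,7-dimethoxy-2,3-dihydro-4H-chromen-4-one
Conditions: BCl3 (1 M in CH2Cl2, 6 equiv), C6HMe5 (6 equiv), CH2Cl2, −78 °C, then 0 °C; MeOH then H2O quench under argon
Reagents that add atoms: none
Why: BCl3 cleaves both aryl benzyl ethers at low temperature, with pentamethylbenzene trapping the benzyl cations by Friedel–Crafts alkylation, and on warming should remove only the C5 methyl ether through the six-membered boron chelate with the C4 carbonyl (chelation-controlled demethylation), leaving the four non-chelated methyl ethers.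

Compound list
1 | 3-hydroxy-4,5-dimethoxybenzaldehyde | COc1cc(C=O)cc(O)c1OC | starting material
2 | 3-(benzyloxy)-4,5-dimethoxybenzaldehyde | COc1cc(C=O)cc(OCc2ccccc2)c1OC | intermediate
3 | triethyl phosphonoacetate | CCOC(=O)CP(=O)(OCC)OCC | starting material
4 | ethyl (E)-3-[3-(benzyloxy)-4,5-dimethoxyphenyl]prop-2-enoate | CCOC(=O)/C=C/c1cc(OC)c(OC)c(OCc2ccccc2)c1 | intermediate
5 | (E)-3-[3-(benzyloxy)-4,5-dimethoxyphenyl]prop-2-en-1-ol | OC/C=C/c1cc(OC)c(OC)c(OCc2ccccc2)c1 | intermediate
6 | (E)-3-[3-(benzyloxy)-4,5-dimethoxyphenyl]prop-2-en-1-yl methyl carbonate | COC(=O)OC/C=C/c1cc(OC)c(OC)c(OCc2ccccc2)c1 | intermediate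
7 | syringaldehyde (4-hydroxy-3,5-dimethoxybenzaldehyde) | COc1cc(C=O)cc(OC)c1O | starting material
8 | 4-(benzyloxy)-3,5-dimethoxybenzaldehyde | COc1cc(C=O)cc(OC)c1OCc1ccccc1 | intermediate
9 | 4-(benzyloxy)-3,5-dimethoxyphenyl formate | COc1cc(OC=O)cc(OC)c1OCc1ccccc1 | intermediate (not isolated)
10 | 4-(benzyloxy)-3,5-dimethoxyphenol | COc1cc(O)cc(OC)c1OCc1ccccc1 | intermediate
11 | 3-(benzyloxy)-6-hydroxy-2,4-dimethoxybenzaldehyde | COc1cc(O)c(C=O)c(OC)c1OCc1ccccc1 | intermediate
12 | 4-(benzyloxy)-3,5-dimethoxy-2-vinylphenol | C=Cc1c(O)cc(OC)c(OCc2ccccc2)c1OC | intermediate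
13 | lithium 4-(benzyloxy)-3,5-dimethoxy-2-vinylphenolate | [Li+].[O-]c1cc(OC)c(OCc2ccccc2)c(OC)c1C=C | intermediate (not isolated)
14 | (S)-2-(benzyloxy)-5-{1-[3-(benzyloxy)-4,5-dimethoxyphenyl]prop-2-en-1-yloxy}-1,3-dimethoxy-4-vinylbenzene | C=C[C@@H](c1cc(OCc2ccccc2)c(OC)c(OC)c1)Oc1cc(OC)c(OCc2ccccc2)c(OC)c1C=C | intermediate
15 | (2S)-6-(benzyloxy)-2-[3-(benzyloxy)-4,5-dimethoxyphenyl]-5,7-dimethoxy-2H-chromene | COc1cc2c(c(OC)c1OCc1ccccc1)C=C[C@@H](c1cc(OCc3ccccc3)c(OC)c(OC)c1)O2 | intermediate
16 | (2R,3S,4S)-6-(benzyloxy)-2-[3-(benzyloxy)-4,5-dimethoxyphenyl]-5,7-dimethoxy-3,4-dihydro-2H-chromene-3,4-diol | COc1cc2c(c(OC)c1OCc1ccccc1)[C@H](O)[C@H](O)[C@@H](c1cc(OCc3ccccc3)c(OC)c(OC)c1)O2 | intermediate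
17 | (2R,3R)-6-(benzyloxy)-2-[3-(benzyloxy)-4,5-dimethoxyphenyl]-3-hydroxy-5,7-dimethoxy-2,3-dihydro-4H-chromen-4-one | COc1cc2c(c(OC)c1OCc1ccccc1)C(=O)[C@H](O)[C@@H](c1cc(OCc3ccccc3)c(OC)c(OC)c1)O2 | intermediate
18 | (2R,3R)-6-(benzyloxy)-2-[3-(benzyloxy)-4,5-dimethoxyphenyl]-3,5,7-trimethoxy-2,3-dihydro-4H-chromen-4-one | COc1cc2c(c(OC)c1OCc1ccccc1)C(=O)[C@H](OC)[C@@H](c1cc(OCc3ccccc3)c(OC)c(OC)c1)O2 | intermediate
19 | (2R,3R)-5,6-dihydroxy-2-(3-hydroxy-4,5-dimethoxyphenyl)-3,7-dimethoxy-2,3-dihydro-4H-chromen-4-one | COc1cc2c(c(O)c1O)C(=O)[C@H](OC)[C@@H](c1cc(O)c(OC)c(OC)c1)O2 | target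

Total step count: 14. Longest linear sequence: 10 steps (steps 5 to 14 from syringaldehyde; the ring B branch, steps 1 to 4 and 9 to 14, is equally long).

Steps most likely to fail, in route order:

Step 9. The branched ether may form with eroded regioselectivity or enantiomeric purity, because the electron-rich branched product can re-ionise on iridium and the ortho-substituted aryloxide attacks slowly. The fallback sets out from 2, uses 12 as the coupling partner and returns at 14. Vinylmagnesium bromide is added to 2 (THF, 0 °C) to give racemic 1-[3-(benzyloxy)-4,5-dimethoxyphenyl]prop-2-en-1-ol F1. Sharpless kinetic resolution (Ti(Oi-Pr)4, D-(−)-diisopropyl tartrate, t-BuOOH, 4 Å MS, CH2Cl2, −20 °C) should consume the S enantiomer as the erythro epoxy alcohol (R)-[3-(benzyloxy)-4,5-dimethoxyphenyl][(S)-oxiran-2-yl]methanol F3 and leave (R)-1-[3-(benzyloxy)-4,5-dimethoxyphenyl]prop-2-en-1-ol F2. Mitsunobu coupling of F2 with 12 (PPh3, DIAD, toluene, −20 °C) should then give 14 with inversion at the carbinol carbon.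

Step 12. Hydride abstraction at C4 may be slow because H4 lies near the plane of ring A in the preferred half-chair, and the acid-labile C4 benzylic alcohol may ionise or C2 may be over-oxidised instead. The fallback sets out from 16 and returns at 18, bypassing 17, by methylating before the ketone exists. Bu2SnO (toluene, reflux, water removal) converts 16 into the 3,4-O-dibutylstannylene acetal of 16 F4. MeI with CsF in DMF should alkylate the equatorial C3 oxygen, the axial C4 oxygen being shielded by the C5 methoxy group, to give (2R,3S,4S)-6-(benzyloxy)-2-[3-(benzyloxy)-4,5-dimethoxyphenyl]-3,5,7-trimethoxy-3,4-dihydro-2H-chromen-4-ol F5. Dess–Martin periodinane (NaHCO3, CH2Cl2, rt) then oxidises the only remaining alcohol to give 18.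

Step 14. BCl3 may over-react by removing a second methyl group, most plausibly the central ring B methyl ether next to the newly formed boron aryloxide or the aliphatic C3 methyl ether, or un-trapped benzyl cations may alkylate the electron-rich rings. The fallback sets out from 18 and returns at 19 with a Lewis acid that acts only where it can chelate. MgI2·OEt2 (toluene/Et2O, 50 to 80 °C) should cleave only the C5 methyl ether, which binds magnesium together with the C4 carbonyl, giving (2R,3R)-6-(benzyloxy)-2-[3-(benzyloxy)-4,5-dimethoxyphenyl]-5-hydroxy-3,7-dimethoxy-2,3-dihydro-4H-chromen-4-one F6. Hydrogenolysis (H2, 1 atm, Pd/C, EtOAc/MeOH, rt) then removes both benzyl groups to give 19.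

Further compounds
F1 | step 9 | racemic 1-[3-(benzyloxy)-4,5-dimethoxyphenyl]prop-2-en-1-ol | C=CC(O)c1cc(OC)c(OC)c(OCc2ccccc2)c1
F2 | step 9 | (R)-1-[3-(benzyloxy)-4,5-dimethoxyphenyl]prop-2-en-1-ol | C=C[C@@H](O)c1cc(OC)c(OC)c(OCc2ccccc2)c1
F3 | step 9 | (R)-[3-(benzyloxy)-4,5-dimethoxyphenyl][(S)-oxiran-2-yl]methanol | O[C@H](c1cc(OC)c(OC)c(OCc2ccccc2)c1)[C@@H]1CO1
F4 | step 12 | 3,4-O-dibutylstannylene acetal of 16 | COc1cc2c(c(OC)c1OCc1ccccc1)[C@@H]1O[Sn](CCCC)(CCCC)O[C@@H]1[C@@H](c1cc(OCc3ccccc3)c(OC)c(OC)c1)O2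
F5 | step 12 | (2R,3S,4S)-6-(benzyloxy)-2-[3-(benzyloxy)-4,5-dimethoxyphenyl]-3,5,7-trimethoxy-3,4-dihydro-2H-chromen-4-ol | COc1cc2c(c(OC)c1OCc1ccccc1)[C@H](O)[C@H](OC)[C@@H](c1cc(OCc3ccccc3)c(OC)c(OC)c1)O2
F6 | step 14 | (2R,3R)-6-(benzyloxy)-2-[3-(benzyloxy)-4,5-dimethoxyphenyl]-5-hydroxy-3,7-dimethoxy-2,3-dihydro-4H-chromen-4-one | COc1cc2c(c(O)c1OCc1ccccc1)C(=O)[C@H](OC)[C@@H](c1cc(OCc3ccccc3)c(OC)c(OC)c1)O2
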